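**Retrosynthetic overview**
1. Target 15 ⇒ Diels–Alder union of (R)-sorbicillinol 14 (diene) with methylene dioxanone 10. This last step forms the bicyclo[2.2.2]octane and the spiro centre. The cyclohexene ring is numbered C1 = C–CO2Me, C2 = CH=, C3 = ether O–CH, C4 = lactone O–CH, C5 = CH–OH, C6 = CH2.
2. 10 ⇒ phosphono lactone 9 (Horner–Wadsworth–Emmons olefination with CH2O).
3. 9 ⇒ acyclic dialdehyde 7: reductive pinacol union of the two formyl carbons makes the C4–C5 bond and closes the cyclohexene, and O4 then lactonises onto the ester tethered at O3. The enabling feature is that C4 and C5 are adjacent oxygen-bearing sp3 carbons of the cyclohexene ring (a 1,2-diol retron), flanked by the C3 ether oxygen that carries the tether and by the C1=C2 enoate whose cis arms hold both formyl groups in reach.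
4. 7 ⇒ double ozonolysis of triene 6 ⇒ alcohol 5 ⇒ ynoate 3 from crotonaldehyde and methyl propiolate.
5. 14 ⇒ sorbicillin 13 ⇒ 2,4-dimethylresorcinol and sorbic acid. Ring order: cyclohexene, then dioxanone (both step 6), then bicyclo[2.2.2]octane (step 10).

Key step: step 6

Assumption: the target is taken exactly as drawn ((R)-configured C(Me)(OH) centre, (3S,4S,5R) cyclohexene unit). For each chiral controller (ProPhenol in step 1, binaphthyl iodyl reagent in step 9) the antipode named is assumed to deliver the configuration drawn; the other antipode is equally accessible and would be used if the sense of induction proved opposite.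

**Step 1**
Reactants: 1 (E)-but-2-enal (crotonaldehyde); 2 methyl propiolate
Product: 3 methyl (4R,5E)-4-hydroxyhept-5-en-2-ynoate
Conditions: (S,S)-ProPhenol (10 mol %), Ph3P=O (20 mol %), Me2Zn (3 equiv), PhMe, 4 °C; aq. NH4Cl
Reagents that add atoms: none
Why: Zn–ProPhenol catalysed enantioselective alkynylation of an enal by the zinc acetylide of methyl propiolate adds to the formyl group only and should set the carbinol centre (R) inside the chiral dinuclear zinc pocket.

**Step 2**
Reactants: 3 methyl (4R,5E)-4-hydroxyhept-5-en-2-ynoate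
Product: 4 methyl (2Z,4R,5E)-4-hydroxy-2-iodohepta-2,5-dienoate
Conditions: NaAlH2(OCH2CH2OMe)2 (Red-Al, 1.6 equiv), THF, −72 °C; then I2 (3 equiv), −72 → −20 °C; aq. KNaC4H4O6 (potassium sodium tartrate) work-up
Reagents that add atoms: iodine, II
Why: Alkoxide-directed trans-hydroalumination of the γ-hydroxy ynoate (hydride to the β-carbon, aluminium held on the α-carbon cis to the carbinol in a five-membered chelate) followed by iododealumination with retention should give the (Z)-α-iodo enoate, which fixes the later cis relation of C3 and C6 across C1=C2.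

**Step 3**
Reactants: 4 methyl (2Z,4R,5E)-4-hydroxy-2-iodohepta-2,5-dienoate
Product: 5 methyl (2E,4R,5E)-4-hydroxy-2-(prop-2-en-1-yl)hepta-2,5-dienoate
Conditions: allylSnBu3 (1.5 equiv), Pd2(dba)3 (2.5 mol %), AsPh3 (10 mol %), CuI (10 mol %), DMF, rt
Reagents that add atoms: allyltributylstannane, C=CC[Sn](CCCC)(CCCC)CCCC
Why: Stille cross-coupling of an α-iodo enoate with an allylstannane proceeds with retention of alkene geometry and tolerates the free hydroxyl.

**Step 4**
Reactants: 5 methyl (2E,4R,5E)-4-hydroxy-2-(prop-2-en-1-yl)hepta-2,5-dienoate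
Product: 6 methyl (2E,4R,5E)-4-[(diethoxyphosphoryl)(ethoxycarbonyl)methoxy]-2-(prop-2-en-1-yl)hepta-2,5-dienoate (epimers at the phosphonate carbon)
Conditions: ethyl diazo(diethoxyphosphoryl)acetate (1.5 equiv, slow addition), Rh2(OAc)4 (2 mol %), PhH, 80 °C
Reagents that add atoms: ethyl diazo(diethoxyphosphoryl)acetate, CCOC(=O)C(=[N+]=[N-])P(=O)(OCC)OCC
Why: Rhodium carbenoid O–H insertion of an acceptor/acceptor diazo phosphonoacetate into a secondary allylic alcohol outruns cyclopropanation and leaves the carbinol centre untouched; the new phosphonate-bearing carbon forms as an inconsequential epimer mixture.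

**Step 5**
Reactants: 6 methyl (2E,4R,5E)-4-[(diethoxyphosphoryl)(ethoxycarbonyl)methoxy]-2-(prop-2-en-1-yl)hepta-2,5-dienoate
Product: 7 methyl (2E,4S)-4-[(diethoxyphosphoryl)(ethoxycarbonyl)methoxy]-5-oxo-2-(2-oxoethyl)pent-2-enoate
Conditions: O3, CH2Cl2, −78 °C (Sudan Red 7B end point); then PPh3 (2.2 equiv), −78 °C → rt; short silica pad, used at once
Reagents that add atoms: ozone, [O-][O+]=O
Why: Ozone cleaves the two electron-rich isolated alkenes (propenyl and allyl) much faster than the electron-poor trisubstituted enoate, so titration to the indicator end point and phosphine reduction should unveil both formyl groups at once under neutral conditions, with volatile by-products.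

**Step 6**
Reactants: 7 methyl (2E,4S)-4-[(diethoxyphosphoryl)(ethoxycarbonyl)methoxy]-5-oxo-2-(2-oxoethyl)pent-2-enoate
Product: 9 methyl (4aS,5R,8aS)-2-(diethoxyphosphoryl)-5-hydroxy-3-oxo-2,3,4a,5,6,8a-hexahydro-1,4-benzodioxine-7-carboxylate (epimers at C2), via trans-diol ester 8 (not isolated)
Conditions: Cp2TiPh (2.3 equiv, made in the flask from Cp2TiCl and PhMgBr, THF, −78 °C); 7 added over 2 h (final 0.01 M), −78 → −20 °C; then HCl (4 M in dioxane), 0 °C → rt
Reagents that add atoms: none
Why: Two equivalents of Cp2TiPh (trivalent titanium) each transfer one electron to a formyl group of 7, and the two titanoxy ketyl radicals, held in reach by the cis arms on the C1=C2 enoate, recombine to the C4–C5 bond. The closest known reaction type is the trans-selective titanocene-mediated pinacol cyclisation of 1,6-dials to cyclohexane-1,2-diols. The carbocycle closes as a six-membered ring by radical–radical union of its two termini (formally 6-exo addition of the C5 ketyl to the C4 carbonyl carbon), and after protonolysis the C4 hydroxyl closes the 1,4-dioxan-2-one by 6-exo-trig acyl substitution on the ethyl ester tethered at O3, with loss of ethanol. C5 should be set trans to C4 because the two bulky, non-chelating Cp2(Ph)Ti–O groups avoid each other in the half-chair transition state (both pseudo-equatorial), and C4 anti to the existing C3 ether (steric minimisation, C3–O pseudo-equatorial), so the all-trans (3S,4S,5R) array derives from the single C3 centre. The step needs chemoselectivity for the aldehydes over the enoate and esters, which the mild reductant secures (the ketyls can reach the enoate only through three- or four-membered rings), and lactonisation at O4 instead of O5, which the tether on O3 secures (six- against seven-membered ring).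

**Step 7**
Reactants: 9 methyl (4aS,5R,8aS)-2-(diethoxyphosphoryl)-5-hydroxy-3-oxo-2,3,4a,5,6,8a-hexahydro-1,4-benzodioxine-7-carboxylate
Product: 10 methyl (4aS,5R,8aS)-5-hydroxy-2-methylidene-3-oxo-2,3,4a,5,6,8a-hexahydro-1,4-benzodioxine-7-carboxylate
Conditions: CH2O (monomeric, THF solution), LiCl, DBU, MeCN, 0 °C
Reagents that add atoms: formaldehyde, C=O
Why: Horner–Wadsworth–Emmons olefination of the α-alkoxy phosphono lactone with formaldehyde under mild Masamune–Roush conditions should give the exocyclic methylene without touching the ring stereocentres.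

**Step 8**
Reactants: 11 2,4-dimethylbenzene-1,3-diol (2,4-dimethylresorcinol); 12 (2E,4E)-hexa-2,4-dienoic acid (sorbic acid)
Product: 13 (2E,4E)-1-(2,4-dihydroxy-3,5-dimethylphenyl)hexa-2,4-dien-1-one (sorbicillin)
Conditions: BF3·OEt2, 90 °C; then H2O
Reagents that add atoms: none
Why: Boron trifluoride-mediated Friedel–Crafts acylation occurs at the only free ring position that is ortho to one hydroxyl and para to the other.

**Step 9**
Reactants: 13 sorbicillin
Product: 14 (6R)-3,6-dihydroxy-2,6-dimethyl-4-[(2E,4E)-hexa-2,4-dienoyl]cyclohexa-2,4-dien-1-one ((R)-sorbicillinol)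
Conditions: (Ra)-2,2'-diiodyl-1,1'-binaphthyl (0.6 equiv, from the diiodide and dimethyldioxirane), CH2Cl2, −40 → 0 °C; cold pH 5 buffer work-up; solution used at once
Reagents that add atoms: (Ra)-2,2'-diiodyl-1,1'-binaphthyl, O=I(=O)c1ccc2ccccc2c1-c1c(I(=O)=O)ccc2ccccc12
Why: Hydroxylative phenol dearomatisation by a chiral aryl iodyl reagent (pentavalent iodine) should proceed by ligand exchange at the free 4'-hydroxyl (the 2'-hydroxyl is locked in a hydrogen bond to the ketone) and sigmatropic oxygen transfer to the less hindered methylated ortho carbon (C5') inside the chiral binaphthyl environment, which sets the (R) quaternary centre.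

**Step 10**
Reactants: 14 (R)-sorbicillinol; 10 methylene dioxanone
Product: 15 target CNP0259039.2
Conditions: cold CH2Cl2 solution of 14 added by syringe pump to 10 (equimolar) in DMF, 0 °C → rt, dark
Reagents that add atoms: none
Why: Diels–Alder reaction of the cyclohexadienone diene of 14 with the captodative exocyclic alkene of 10 joins C5 of the diene to the methylene carbon and C2 to the oxygenated carbon in a pure one-to-one addition that keeps every atom of both partners (slow addition keeps 14 dilute, so that trapping by 10 should outrun its dimerisation); addition to the diene face syn to the tertiary hydroxyl, with the lactone carbonyl endo and from the lactone face that carries the C8a–H, should set both bridgeheads and the spiro centre, and the adduct tautomerises to the hydrogen-bonded exocyclic enol drawn.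

**Compound list**
1 | (E)-but-2-enal | C/C=C/C=O | starting material
2 | methyl propiolate | C#CC(=O)OC | starting material
3 | methyl (4R,5E)-4-hydroxyhept-5-en-2-ynoate | C/C=C/[C@@H](O)C#CC(=O)OC | intermediate
4 | methyl (2Z,4R,5E)-4-hydroxy-2-iodohepta-2,5-dienoate | C/C=C/[C@@H](O)/C=C(\I)C(=O)OC | intermediate
5 | methyl (2E,4R,5E)-4-hydroxy-2-(prop-2-en-1-yl)hepta-2,5-dienoate | C/C=C/[C@@H](O)/C=C(\CC=C)C(=O)OC | intermediate
6 | methyl (2E,4R,5E)-4-[(diethoxyphosphoryl)(ethoxycarbonyl)methoxy]-2-(prop-2-en-1-yl)hepta-2,5-dienoate | C/C=C/[C@@H](OC(P(=O)(OCC)OCC)C(=O)OCC)/C=C(\CC=C)C(=O)OC | intermediate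
7 | methyl (2E,4S)-4-[(diethoxyphosphoryl)(ethoxycarbonyl)methoxy]-5-oxo-2-(2-oxoethyl)pent-2-enoate | O=C[C@@H](OC(P(=O)(OCC)OCC)C(=O)OCC)/C=C(\CC=O)C(=O)OC | intermediate
8 | ethyl 2-(diethoxyphosphoryl)-2-{[(1S,5R,6S)-5,6-dihydroxy-3-(methoxycarbonyl)cyclohex-2-en-1-yl]oxy}acetate | CCOC(=O)C(P(=O)(OCC)OCC)O[C@H]1C=C(C(=O)OC)C[C@@H](O)[C@@H]1O | intermediate
9 | methyl (4aS,5R,8aS)-2-(diethoxyphosphoryl)-5-hydroxy-3-oxo-2,3,4a,5,6,8a-hexahydro-1,4-benzodioxine-7-carboxylate | CCOP(=O)(OCC)C1O[C@H]2C=C(C(=O)OC)C[C@@H](O)[C@@H]2OC1=O | intermediate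
10 | methyl (4aS,5R,8aS)-5-hydroxy-2-methylidene-3-oxo-2,3,4a,5,6,8a-hexahydro-1,4-benzodioxine-7-carboxylate | C=C1O[C@H]2C=C(C(=O)OC)C[C@@H](O)[C@@H]2OC1=O | intermediate
11 | 2,4-dimethylbenzene-1,3-diol | Cc1ccc(O)c(C)c1O | starting material
12 | (2E,4E)-hexa-2,4-dienoic acid | C/C=C/C=C/C(=O)O | starting material
13 | sorbicillin | C/C=C/C=C/C(=O)c1cc(C)c(O)c(C)c1O | intermediate
14 | (R)-sorbicillinol | C/C=C/C=C/C(=O)C1=C[C@@](C)(O)C(=O)C(C)=C1O | intermediate
15 | target CNP0259039.2 | C/C=C/C=C/C(O)=C1/C(=O)[C@@]2(C)C(=O)[C@](C)(O)[C@@H]1C[C@]21O[C@H]2C=C(C(=O)OC)C[C@@H](O)[C@@H]2OC1=O | target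

**Step count**
Total: 10 steps. Longest linear sequence: 8 steps (steps 1–7 and 10).

**Steps most likely to fail**

1. Step 6. The titanocene may reduce the unactivated aliphatic formyl group too slowly, the doubly activated C3–H of 7 may enolise before coupling (erosion of the C3 centre), or trans selectivity may be incomplete. The fallback sets out from 7 and comes back at 9. SmI2 (THF, t-BuOH, −78 °C) performs the chelation-controlled pinacol cyclisation that is established for α-alkoxy 1,6-dialdehydes and should give the cis-4,5-diol anti to the C3 ether. Its O4 samarium alkoxide lactonises to methyl (4aS,5S,8aS)-2-(diethoxyphosphoryl)-5-hydroxy-3-oxo-2,3,4a,5,6,8a-hexahydro-1,4-benzodioxine-7-carboxylate F1 (the C5 epimer of 9). The C5 carbinol is then corrected by Dess–Martin oxidation (NaHCO3, CH2Cl2) to methyl (4aR,8aS)-2-(diethoxyphosphoryl)-3,5-dioxo-2,3,4a,5,6,8a-hexahydro-1,4-benzodioxine-7-carboxylate F2, followed by Luche reduction (NaBH4, CeCl3·7H2O, MeOH, −78 °C). Axial hydride delivery should give the equatorial alcohol trans to O4, which is 9.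

2. Step 9. Enantioinduction may be low, oxygen may be transferred to the other methylated ortho carbon (C3'), or the o-quinol may dimerise during work-up. The fallback sets out from 13 and comes back at 14. Wessely acetoxylation with Pb(OAc)4 (AcOH/CH2Cl2, 0 °C) should give the storable racemic O-acetylsorbicillinol F3. Preparative HPLC on a chiral stationary phase separates (R)-O-acetylsorbicillinol F4. K2CO3 in MeOH at 0 °C then releases 14 immediately before step 10.

3. Step 10. The diene may add to the wrong face of the methylene lactone, add exo, or dimerise faster than it is trapped. The fallback sets out from 7 and comes back at 15. The titanocene coupling is worked up with pH 7 buffer so that diol 8 is isolated, and olefination as in step 7 gives ethyl 2-{[(1S,5R,6S)-5,6-dihydroxy-3-(methoxycarbonyl)cyclohex-2-en-1-yl]oxy}prop-2-enoate F5. Diels–Alder reaction of this acyclic dienophile with 14 has no ring face to discriminate, so the spiro configuration depends only on ester-endo addition and the diene face; it should give the hydroxy ester adduct F6 (the ring-opened ethyl ester of 15). Acid-catalysed lactonisation (camphorsulfonic acid, PhMe, 60 °C) at O4 then closes the dioxanone to 15.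

**Further compounds**
F1 | step 6 | methyl (4aS,5S,8aS)-2-(diethoxyphosphoryl)-5-hydroxy-3-oxo-2,3,4a,5,6,8a-hexahydro-1,4-benzodioxine-7-carboxylate | CCOP(=O)(OCC)C1O[C@H]2C=C(C(=O)OC)C[C@H](O)[C@@H]2OC1=O
F2 | step 6 | methyl (4aR,8aS)-2-(diethoxyphosphoryl)-3,5-dioxo-2,3,4a,5,6,8a-hexahydro-1,4-benzodioxine-7-carboxylate | CCOP(=O)(OCC)C1O[C@H]2C=C(C(=O)OC)CC(=O)[C@@H]2OC1=O
F3 | step 9 | racemic O-acetylsorbicillinol | C/C=C/C=C/C(=O)C1=CC(C)(OC(C)=O)C(=O)C(C)=C1O
F4 | step 9 | (R)-O-acetylsorbicillinol | C/C=C/C=C/C(=O)C1=C[C@@](C)(OC(C)=O)C(=O)C(C)=C1O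
F5 | step 10 | ethyl 2-{[(1S,5R,6S)-5,6-dihydroxy-3-(methoxycarbonyl)cyclohex-2-en-1-yl]oxy}prop-2-enoate | C=C(O[C@H]1C=C(C(=O)OC)C[C@@H](O)[C@@H]1O)C(=O)OCC
F6 | step 10 | hydroxy ester adduct (ring-opened ethyl ester of 15) | C/C=C/C=C/C(O)=C1/C(=O)[C@@]2(C)C(=O)[C@](C)(O)[C@@H]1C[C@@]2(O[C@H]1C=C(C(=O)OC)C[C@@H](O)[C@@H]1O)C(=O)OCC
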